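A small charge went further in these two runs than a large one: Monday's 0.070 M read 69% target at 5.00 min, while Sunday's 0.41 M read at most 38%, at 2.50 min.

| flask | starting material | remark | time |
|---|---|---|---|
| Monday's | 0.070 M | run made earlier |  |
| Sunday's | 0.41 M | run made earlier |  |
| maple | 0.53 M |  | 10 min |
| elm | 0.12 M |  | 15 min |

- Monday's (time / min: target / %): 0.417: 20; 1.33: 46; 2.50: 57; 4.00: 64; 5.00: 69
- Sunday's (time / min: target / %): 0.417: 23; 0.833: 25; 1.33: 34; 2.50: 38; 5.00: 35

(scatter of a reading: 2 percentage points)

- in percentages every species weighs as the starting material in it: one side product counts as two
- steps under discussion: starting material + target -> side product; starting material <-> dormant form; starting material <-> target + by-product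

- the winner by amount of target, in percent of the starting material charged; "neither" if no more than 2 percentage points parts them (maple / elm / neither)
- how much target is there at the end, in percent of the starting material charged: maple
- how much target is there at the end, in percent of the starting material charged: elm

Starting material splits reversibly into target and by-product, and such a split goes further on dilution. Take y as target's share of a charge c, and count the dormant form with the starting material, since it returns. Then, setting side product aside for now, K = [target][by-product]/([starting material] + [dormant form]) = c·y·y/(1 − y). Sunday's best reading gives this ceiling quotient, an apparent equilibrium constant, as 0.0955 M.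

For maple we iterate. Ignoring the loss of starting material gives y = √(K/c) = 42.4%; putting that back into the bracket gives 32.2%, and one more round gives 35.0%, closing on 34.4%. The same equation gives elm 57.9% and Monday's charge 67.0%, against the 69% read there.

Now we put these answers back once more. Sunday's target then fell to 35%, which is 0.0329 min⁻¹. That is soft, with a scatter of 2 percentage points per reading. Starting material + target gives side product, and that partner falls during a run, so what follows is a rough estimate of our own: we hold the partner at (1 − y)c, dormant form counted in, and take target's loss constant in proportion to it. On that estimate maple loses 0.0450 min⁻¹ and elm 0.00654 min⁻¹, faster in maple. Our reckoning ends at 21.9% for maple and 52.5% for elm.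

The forecast says 29% for maple and 58% for elm (“Elm clearly wins”), which for maple stands above our figure.

The flasks give 22.1% for maple and 54.4% for elm, so elm wins.

    starting material + target → side product (k = 0.00960 L mol⁻¹ s⁻¹)
    starting material ⇌ dormant form (K = 0.580, k = 0.0160 s⁻¹)
    starting material ⇌ target + by-product (K = 0.280 M, k = 0.0110 s⁻¹)

At 10.0 min, maple holds 47.1% side product, more than its target. Now take maple's neighbour, charged with 0.32 M and read at the same time. The ceiling quotient gives it 41.7%, and the same loss brings that to 32.8%; that flask gave 33.4%.

Readings and results are simulated for substances that don't exist; noise was put on by code.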